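**Retrosynthetic overview**
1. Target 20 ← hydrogenolysis of 7-benzyl ether 19 ← oxidative ring closure of 2'-hydroxychalcone 17 (ring C is the only ring formed, and it is formed last).
2. Chalcone 17 ← intermolecular Claisen–Schmidt aldol condensation of acetophenone 14 (ring A) with 4-methoxybenzaldehyde 15 (ring B); this is the key C–C bond.
3. 14 ← selective 4-O-benzylation of 13 ← BCl3 ortho-demethylation and MOM removal from symmetric ketone 11.
4. 11 ← two successive directed ortho-lithiations of 1,2,4,5-tetramethoxybenzene 4 (first installs the future 7-oxygen, second the acetyl group).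
5. 4 ← Dakin oxidation and methylation of cheap 2,4,5-trimethoxybenzaldehyde 1; rings A and B are bought as benzene rings.

Assumption: the target has no stereocentre and is achiral, so "single enantiomer" needs no stereocontrol; the only stereo-elements on the way are the E-alkene of 17 and racemic, transient centres in 10, 16 and 18.

**Route**

Step 1
Reactants: 1 2,4,5-trimethoxybenzaldehyde
Product: 3 2,4,5-trimethoxyphenol, via aryl formate 2 (not isolated)
Conditions: 30% H2O2 (1.3 equiv), cat. H2SO4, MeOH, rt, 12 h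
Reagents that add atoms: hydrogen peroxide OO
Why: Acid-catalysed Dakin (Baeyer–Villiger-type) oxidation, in which the electron-rich aryl group migrates to oxygen and the formate 2 is methanolysed in the flask.

Step 2
Reactants: 3 2,4,5-trimethoxyphenol
Product: 4 1,2,4,5-tetramethoxybenzene
Conditions: MeI (1.5 equiv), K2CO3 (2 equiv), acetone, reflux, N2, 12 h
Reagents that add atoms: iodomethane CI
Why: Williamson ether synthesis (SN2 O-methylation of the phenoxide), run under N2 because the phenol is air-sensitive.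

Step 3
Reactants: 4 1,2,4,5-tetramethoxybenzene
Product: 7 2,3,5,6-tetramethoxyphenol, via aryllithium 5 (not isolated), via arylboronate 6 (not isolated)
Conditions: n-BuLi (1.1 equiv), THF, 0 °C to rt, 2 h; B(OMe)3 (1.5 equiv), −78 °C to rt; AcOH, 30% H2O2, 0 °C to rt
Reagents that add atoms: hydrogen peroxide OO
Why: Directed ortho-metalation at one of the two equivalent C–H positions flanked by two OMe groups, then borylation and boronate oxidation (1,2-aryl shift from boron to oxygen) give the phenol.

Step 4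
Reactants: 7 2,3,5,6-tetramethoxyphenol
Product: 8 3-(methoxymethoxy)-1,2,4,5-tetramethoxybenzene
Conditions: NaH (1.2 equiv), THF/DMF, 0 °C; MOMCl (1.2 equiv), 0 °C to rt
Reagents that add atoms: chloromethyl methyl ether COCCl
Why: Williamson-type O-alkylation of the hindered phenoxide with a very reactive alpha-chloro ether gives a base-stable MOM ether with no ortho C–H, so the next lithiation can only go to the last ring position.

Step 5
Reactants: 8 3-(methoxymethoxy)-1,2,4,5-tetramethoxybenzene
Product: 11 1-[4-(methoxymethoxy)-2,3,5,6-tetramethoxyphenyl]ethan-1-one, via aryllithium 9 (not isolated), via hemiaminal alkoxide 10 (not isolated)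
Conditions: n-BuLi (1.2 equiv), TMEDA (1.2 equiv), THF, 0 °C, 1.5 h; MeC(O)N(OMe)Me (1.5 equiv), −78 to 0 °C; sat. aq NH4Cl
Reagents that add atoms: N-methoxy-N-methylacetamide CC(=O)N(C)OC
Why: A second directed ortho-metalation at the only remaining ring C–H is followed by a Weinreb ketone synthesis, whose chelated tetrahedral adduct 10 survives until work-up and so prevents over-addition.

Step 6
Reactants: 11 1-[4-(methoxymethoxy)-2,3,5,6-tetramethoxyphenyl]ethan-1-one
Product: 13 1-(2,4-dihydroxy-3,5,6-trimethoxyphenyl)ethan-1-one, via boron chelate 12 (not isolated)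
Conditions: BCl3 (2.5 equiv, 1 M in CH2Cl2), CH2Cl2, −78 to 0 °C, 1–2 h; ice/H2O
Reagents that add atoms: none
Why: Carbonyl-directed Lewis-acid demethylation, in which BCl3 bound to the ketone cleaves exactly one ortho OMe through a six-membered chelate (the chelated carbonyl then no longer activates the second one) and also cleaves the MOM acetal.

Step 7
Reactants: 13 1-(2,4-dihydroxy-3,5,6-trimethoxyphenyl)ethan-1-one
Product: 14 1-[4-(benzyloxy)-2-hydroxy-3,5,6-trimethoxyphenyl]ethan-1-one
Conditions: BnBr (1.05 equiv), K2CO3 (1.2 equiv), acetone, reflux, 6–8 h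
Reagents that add atoms: benzyl bromide BrCc1ccccc1
Why: Williamson etherification is selective for the 4-OH because the 2-OH is tied up in a hydrogen bond to the ketone and is much less acidic and nucleophilic.

Step 8
Reactants: 14 1-[4-(benzyloxy)-2-hydroxy-3,5,6-trimethoxyphenyl]ethan-1-one; 15 4-methoxybenzaldehyde
Product: 17 (E)-1-[4-(benzyloxy)-2-hydroxy-3,5,6-trimethoxyphenyl]-3-(4-methoxyphenyl)prop-2-en-1-one, via aldol adduct 16 (not isolated)
Conditions: KOH (50% aq, 10 equiv), EtOH, rt, 48 h; cold 1 M HCl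
Reagents that add atoms: none
Why: Claisen–Schmidt crossed aldol condensation, where only the ketone can enolise and only the aldehyde lacks alpha-hydrogens, and E1cB dehydration of 16 gives the conjugated E-enone under thermodynamic control.

Step 9
Reactants: 17 (E)-1-[4-(benzyloxy)-2-hydroxy-3,5,6-trimethoxyphenyl]-3-(4-methoxyphenyl)prop-2-en-1-one
Product: 19 7-(benzyloxy)-5,6,8-trimethoxy-2-(4-methoxyphenyl)-4H-chromen-4-one, via flavanone 18 (not isolated)
Conditions: I2 (10 mol%), DMSO, 130 °C, 3 h; aq Na2S2O3 work-up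
Reagents that add atoms: none
Why: Iodine/DMSO oxidative cyclisation of a 2'-hydroxychalcone, by intramolecular oxa-Michael addition to flavanone 18, alpha-iodination and loss of HI, with DMSO reoxidising HI to I2.

Step 10
Reactants: 19 7-(benzyloxy)-5,6,8-trimethoxy-2-(4-methoxyphenyl)-4H-chromen-4-one
Product: 20 7-hydroxy-5,6,8-trimethoxy-2-(4-methoxyphenyl)-4H-chromen-4-one
Conditions: H2 (1 atm), Pd/C (10 wt% Pd on carbon, 10 mol% Pd), EtOAc/MeOH 1:1, rt, 2–4 h, stopped at full conversion
Reagents that add atoms: none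
Why: Catalytic hydrogenolysis cleaves the benzyl–oxygen bond only; the methyl ethers are inert and the conjugated chromone C2=C3 bond is reduced far more slowly.

**Compound list**
1 | 2,4,5-trimethoxybenzaldehyde | COc1cc(OC)c(OC)cc1C=O | starting material
2 | 2,4,5-trimethoxyphenyl formate | COc1cc(OC)c(OC)cc1OC=O | intermediate (not isolated)
3 | 2,4,5-trimethoxyphenol | COc1cc(OC)c(OC)cc1O | intermediate
4 | 1,2,4,5-tetramethoxybenzene | COc1cc(OC)c(OC)cc1OC | intermediate
5 | 2,3,5,6-tetramethoxyphenyllithium | [Li]c1c(OC)c(OC)cc(OC)c1OC | intermediate (not isolated)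
6 | dimethyl (2,3,5,6-tetramethoxyphenyl)boronate | COB(OC)c1c(OC)c(OC)cc(OC)c1OC | intermediate (not isolated)
7 | 2,3,5,6-tetramethoxyphenol | COc1cc(OC)c(OC)c(O)c1OC | intermediate
8 | 3-(methoxymethoxy)-1,2,4,5-tetramethoxybenzene | COCOc1c(OC)c(OC)cc(OC)c1OC | intermediate
9 | 4-(methoxymethoxy)-2,3,5,6-tetramethoxyphenyllithium | [Li]c1c(OC)c(OC)c(OCOC)c(OC)c1OC | intermediate (not isolated)
10 | lithium 1-[methoxy(methyl)amino]-1-[4-(methoxymethoxy)-2,3,5,6-tetramethoxyphenyl]ethan-1-olate (racemic) | CC(O[Li])(N(C)OC)c1c(OC)c(OC)c(OCOC)c(OC)c1OC | intermediate (not isolated)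
11 | 1-[4-(methoxymethoxy)-2,3,5,6-tetramethoxyphenyl]ethan-1-one | CC(=O)c1c(OC)c(OC)c(OCOC)c(OC)c1OC | intermediate
12 | 1-[2,4-bis(dichloroboryloxy)-3,5,6-trimethoxyphenyl]ethan-1-one | CC(=O)c1c(OB(Cl)Cl)c(OC)c(OB(Cl)Cl)c(OC)c1OC | intermediate (not isolated)
13 | 1-(2,4-dihydroxy-3,5,6-trimethoxyphenyl)ethan-1-one | CC(=O)c1c(O)c(OC)c(O)c(OC)c1OC | intermediate
14 | 1-[4-(benzyloxy)-2-hydroxy-3,5,6-trimethoxyphenyl]ethan-1-one | CC(=O)c1c(O)c(OC)c(OCc2ccccc2)c(OC)c1OC | intermediate
15 | 4-methoxybenzaldehyde | COc1ccc(C=O)cc1 | starting material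
16 | 1-[4-(benzyloxy)-2-hydroxy-3,5,6-trimethoxyphenyl]-3-hydroxy-3-(4-methoxyphenyl)propan-1-one (racemic) | COc1ccc(C(O)CC(=O)c2c(O)c(OC)c(OCc3ccccc3)c(OC)c2OC)cc1 | intermediate (not isolated)
17 | (E)-1-[4-(benzyloxy)-2-hydroxy-3,5,6-trimethoxyphenyl]-3-(4-methoxyphenyl)prop-2-en-1-one | COc1ccc(/C=C/C(=O)c2c(O)c(OC)c(OCc3ccccc3)c(OC)c2OC)cc1 | intermediate
18 | 7-(benzyloxy)-5,6,8-trimethoxy-2-(4-methoxyphenyl)chroman-4-one (racemic) | COc1ccc(C2CC(=O)c3c(OC)c(OC)c(OCc4ccccc4)c(OC)c3O2)cc1 | intermediate (not isolated)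
19 | 7-(benzyloxy)-5,6,8-trimethoxy-2-(4-methoxyphenyl)-4H-chromen-4-one | COc1ccc(-c2cc(=O)c3c(OC)c(OC)c(OCc4ccccc4)c(OC)c3o2)cc1 | intermediate
20 | 7-hydroxy-5,6,8-trimethoxy-2-(4-methoxyphenyl)-4H-chromen-4-one (7-hydroxy-4',5,6,8-tetramethoxyflavone) | COc1ccc(-c2cc(=O)c3c(OC)c(OC)c(O)c(OC)c3o2)cc1 | target

**Step count and risks**
Total steps: 10. Longest linear sequence: 10 steps (1 to 20); 15 is bought.

Most likely to fail, first: step 5. The hindered aryllithium 9 may deprotonate the Weinreb amide instead of adding to it. The fallback sets out from 8 and comes back at 11. Lithiate 8 as before and trap 9 at −78 °C with acetaldehyde, a smaller and more electrophilic partner, to give the racemic carbinol 1-[4-(methoxymethoxy)-2,3,5,6-tetramethoxyphenyl]ethan-1-ol F1. Then oxidise the benzylic alcohol with Dess–Martin periodinane (NaHCO3-buffered CH2Cl2, rt) to ketone 11.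

Second: step 6. BCl3 may over-demethylate (second ortho OMe, or an OMe next to the freed 4-oxygen), and the following benzylation then inherits a mixture. The fallback sets out from 11 and comes back at 14, bypassing 13. Remove the MOM group with catalytic HCl in MeOH at 50 °C to give 1-(4-hydroxy-2,3,5,6-tetramethoxyphenyl)ethan-1-one F2. Benzylate its only OH (BnBr, K2CO3, DMF, rt) to give 1-[4-(benzyloxy)-2,3,5,6-tetramethoxyphenyl]ethan-1-one F3. Then cleave one ortho OMe with MgI2·OEt2 (Et2O/toluene, 60 °C), a mild chelation-controlled reagent that leaves the remote benzyl ether alone, to reach 14 directly.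

Third: step 9, together with the slow condensation in step 8 that feeds it. The iodine/DMSO closure can stall at the flavanone, or the HI formed can attack the benzyl ether or the 5-OMe. The fallback sets out from 14 and comes back at 19, replacing the chalcone by a 1,3-diketone. Treat 14 with LiN(SiMe3)2 (3.2 equiv, THF, −78 °C) to form the phenoxide-enolate dianion and C-acylate it with 4-methoxybenzoyl chloride (intermolecular Claisen condensation). This gives 1-[4-(benzyloxy)-2-hydroxy-3,5,6-trimethoxyphenyl]-3-(4-methoxyphenyl)propane-1,3-dione F4. Cyclodehydrate F4 with catalytic TsOH in toluene at 80 °C to give flavone 19; no oxidant is needed.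

**Further compounds**
F1 | step 5 | 1-[4-(methoxymethoxy)-2,3,5,6-tetramethoxyphenyl]ethan-1-ol (racemic) | CC(O)c1c(OC)c(OC)c(OCOC)c(OC)c1OC
F2 | step 6 | 1-(4-hydroxy-2,3,5,6-tetramethoxyphenyl)ethan-1-one | CC(=O)c1c(OC)c(OC)c(O)c(OC)c1OC
F3 | step 6 | 1-[4-(benzyloxy)-2,3,5,6-tetramethoxyphenyl]ethan-1-one | CC(=O)c1c(OC)c(OC)c(OCc2ccccc2)c(OC)c1OC
F4 | step 9 | 1-[4-(benzyloxy)-2-hydroxy-3,5,6-trimethoxyphenyl]-3-(4-methoxyphenyl)propane-1,3-dione | COc1ccc(C(=O)CC(=O)c2c(O)c(OC)c(OCc3ccccc3)c(OC)c2OC)cc1
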